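Everything rests on cutting the enol-lactone bond O–C19 together with C4–C5, which reduces ring A and the lactone to a monocyclic tropone carrying a methylketene on a three-carbon tether. The feature used is the C5–C6 junction of ring B: C5 is the lone saturated carbon of the seven-membered triene and C6 carries the lactone oxygen, which is what remains after a ketene has bonded through its carbonyl carbon to a tropone oxygen and through its other carbon to the ring position next door. One intramolecular [8+2] cycloaddition thus forms two rings, two skeletal bonds and the C4/C5 stereocentres, relayed from the C1 silyl ether. The precursor is a 5-bromotropone with the (R)-silyloxy ketene chain at C10.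

Key step: step 8

Remark: skeletal atoms carry icetexane numbers (ring A: C1–C5 and C10; ring B: C5–C10 and C20; ring C: C8, C9, C11–C14; C18 = methyl on C4; C19 = lactone carbonyl); the target is (1R,4S,5R), and C4 of every open-chain intermediate is left racemic because it becomes the sp2 ketene carbon.

Step 1
Reactants: 1 dimethyl 2-methylpentanedioate
Product: 2 5-methoxy-4-methyl-5-oxopentanoic acid
Conditions: Candida antarctica lipase B (immobilised), pH 7 phosphate buffer/MTBE, 25 °C
Reagents that add atoms: water (O)
Why: Lipase-catalysed regioselective ester hydrolysis, in which the enzyme's acyl pocket rejects the α-branched ester so that only the unbranched CO2Me is cleaved and the free acid sits at the future C1 terminus.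

Step 2
Reactants: 2 5-methoxy-4-methyl-5-oxopentanoic acid
Product: 4 methyl 6-diazo-2-methyl-5-oxohexanoate, via acid chloride 3 (not isolated)
Conditions: (COCl)2, DMF (cat.), CH2Cl2, 0 → 25 °C; concentrate; CH2N2 (3 equiv), Et2O, 0 °C
Reagents that add atoms: diazomethane (C=[N+]=[N-])
Why: Acid chloride formation followed by acylation of diazomethane (first stage of the Arndt–Eistert sequence), a second equivalent of diazomethane taking up the HCl.

Step 3
Reactants: 4 methyl 6-diazo-2-methyl-5-oxohexanoate, 5 4-bromoanisole
Product: 7 methyl 5-(3-bromo-6-methoxycyclohepta-2,4,6-trien-1-yl)-2-methyl-5-oxopentanoate, via norcaradiene 6 (not isolated)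
Conditions: Rh2(O2CCF3)4 (1 mol%), neat 5 (20 equiv), slow addition of 4, 25 °C; excess 5 distilled off
Reagents that add atoms: none
Why: Buchner reaction, in which the electrophilic rhodium carbenoid cyclopropanates one of the two symmetry-equivalent unsubstituted CH=CH bonds of the arene and norcaradiene 6 opens by 6π electrocyclic ring opening, placing the acyl-bearing carbon C10 between C5 and C20 as a single constitutional isomer (C10 forms racemic and becomes sp2 in step 4; the C4–H next to the ester is deactivated toward carbenoid insertion).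

Step 4
Reactants: 7 methyl 5-(3-bromo-6-methoxycyclohepta-2,4,6-trien-1-yl)-2-methyl-5-oxopentanoate
Product: 10 methyl 5-(6-bromo-3-oxocyclohepta-1,4,6-trien-1-yl)-2-methyl-5-oxopentanoate, via conjugated triene isomer 8 (not isolated), via methoxytropylium tetrafluoroborate 9 (not isolated)
Conditions: DBU (0.1 equiv), CH2Cl2, 25 °C; Ph3CBF4 (1.3 equiv), 0 → 25 °C; LiBr (3 equiv), MeCN, 40 °C
Reagents that add atoms: none
Why: Base-mediated double-bond isomerisation moves the acyl group into conjugation and frees a ring CH2, hydride abstraction by the trityl cation gives alkoxytropylium 9, and SN2 O-demethylation by bromide releases the tropone with the carbonyl at C6 while avoiding ipso attack of water at C9–Br.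

Step 5
Reactants: 10 methyl 5-(6-bromo-3-oxocyclohepta-1,4,6-trien-1-yl)-2-methyl-5-oxopentanoate
Product: 11 methyl (5R)-5-(6-bromo-3-oxocyclohepta-1,4,6-trien-1-yl)-5-hydroxy-2-methylpentanoate
Conditions: RuCl[(R,R)-TsDPEN](p-cymene) (1 mol%), HCO2H/Et3N (5:2), EtOAc, 25 °C
Reagents that add atoms: none
Why: Asymmetric transfer hydrogenation by outer-sphere Ru–H/N–H delivery to the polarised side-chain ketone, the troponyl ring taking the role of the aryl group so that the (R,R) ligand should set (R)-C1 as it does for aryl alkyl ketones, while the vinylogous tropone carbonyl is not hydride-accepting.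

Step 6
Reactants: 11 methyl (5R)-5-(6-bromo-3-oxocyclohepta-1,4,6-trien-1-yl)-5-hydroxy-2-methylpentanoate
Product: 12 methyl (5R)-5-(6-bromo-3-oxocyclohepta-1,4,6-trien-1-yl)-5-[(tert-butyldimethylsilyl)oxy]-2-methylpentanoate
Conditions: TBSCl, imidazole, DMF, 25 °C
Reagents that add atoms: tert-butyldimethylsilyl chloride (CC(C)(C)[Si](C)(C)Cl)
Why: Standard silylation of a secondary alcohol, which blocks δ-lactonisation onto C19 and supplies the group that later biases the ring A transition state.

Step 7
Reactants: 12 methyl (5R)-5-(6-bromo-3-oxocyclohepta-1,4,6-trien-1-yl)-5-[(tert-butyldimethylsilyl)oxy]-2-methylpentanoate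
Product: 13 (5R)-5-(6-bromo-3-oxocyclohepta-1,4,6-trien-1-yl)-5-[(tert-butyldimethylsilyl)oxy]-2-methylpentanoic acid
Conditions: Me3SnOH (5 equiv), ClCH2CH2Cl, 70 °C; then 0.5 M HCl wash, 0 °C
Reagents that add atoms: trimethyltin hydroxide (C[Sn](C)(C)O)
Why: Neutral ester cleavage with Me3SnOH (acyl transfer to tin, then protonation), which spares the silyl ether and the hydroxide-sensitive bromotropone.

Step 8
Reactants: 13 (5R)-5-(6-bromo-3-oxocyclohepta-1,4,6-trien-1-yl)-5-[(tert-butyldimethylsilyl)oxy]-2-methylpentanoic acid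
Product: 16 (1R,4S,5R)-9-bromo-1-[(tert-butyldimethylsilyl)oxy] tricyclic cycloheptatriene enol lactone, via acid chloride 14 (not isolated), via ketene 15 (not isolated)
Conditions: 1-chloro-N,N,2-trimethylprop-1-en-1-amine (1.1 equiv), CH2Cl2, 0 → 25 °C; then syringe-pump addition to iPr2NEt (5 equiv), toluene (0.005 M), 80 °C
Reagents that add atoms: none
Why: Proposed new method: the neutral chloroenamine makes acid chloride 14 without touching the tropone (oxalyl chloride would turn it into a chlorotropylium salt), and iPr2NEt then eliminates HCl to give methylketene 15, whose carbonyl carbon C19 is attacked by the tropone oxygen while the enolate-like carbon C4 bonds to the neighbouring ring carbon C5, a ten-electron [8+2] process that may be concerted but asynchronous or pass through an acyloxytropylium enolate. The nearest precedent is the bimolecular [8+2] addition of aryl- and halo-substituted ketenes to tropone, which furnishes 3,3a-dihydro-2H-cyclohepta[b]furan-2-ones; an intramolecular case with a dialkylketene is not known. The lactone closes as a five-membered ring through O–C19 and C4–C5 (5-exo attack of C4 on the tropylium carbon once O–C19 is in place), and the same C4–C5 bond closes ring A as a six-membered carbocycle by a chair-like 6-exo approach of the C1–C2–C3 tether to C5. C4 and C5 form cis because C19 and C6 must share the bridging oxygen, and their absolute sense is relayed from C1: the silyloxy group should lie in the tropone plane next to C20–H (equatorial in the forming chair), where it avoids the axial hydrogens on C3 and C5 and keeps its C–O bond out of alignment with the electron-poor ring π-system, so that (1R) leads to (4S,5R) with the C1 oxygen cis to C19. Two selectivities are required, ten-electron addition in preference to cyclobutanone formation at C5=C10 and bonding at C5 in preference to C7; the first rests on the nucleophilic tropone oxygen, the reluctance of a dialkylketene to add to an electron-poor C=C bond and high dilution against dimerisation, the second on the three-atom tether, which cannot span to C7. The double bonds C6=C7, C8=C9 and C10=C20 arise directly, and 80 °C keeps the product below the onset of 1,5-hydrogen shifts.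

Step 9
Reactants: 16 (1R,4S,5R)-9-bromo-1-[(tert-butyldimethylsilyl)oxy] tricyclic cycloheptatriene enol lactone
Product: 17 (1R,4S,5R)-1-[(tert-butyldimethylsilyl)oxy]-9-(trimethylstannyl) tricyclic cycloheptatriene enol lactone
Conditions: Me3SnSnMe3, Pd(PPh3)4 (5 mol%), 1,4-dioxane, 80 °C
Reagents that add atoms: hexamethylditin (C[Sn](C)(C)[Sn](C)(C)C)
Why: Palladium-catalysed stannylation of an alkenyl bromide (oxidative addition to zerovalent palladium, Sn–Sn transmetalation, reductive elimination) under neutral conditions that spare the enol lactone and the silyl ether.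

Step 10
Reactants: 18 diisopropyl squarate
Product: 20 3-isopropoxy-4-isopropylcyclobut-3-ene-1,2-dione, via squarate adduct 19 (not isolated)
Conditions: iPrMgCl, THF, −78 °C; aq. NH4Cl; then 12 M HCl (cat.), CH2Cl2, 25 °C
Reagents that add atoms: isopropylmagnesium chloride (CC(C)[Mg]Cl)
Why: Grignard 1,2-addition to one squarate carbonyl followed by acid-induced allylic ionisation and loss of isopropanol, the usual route from dialkyl squarates to alkyl alkoxy cyclobutenediones.

Step 11
Reactants: 20 3-isopropoxy-4-isopropylcyclobut-3-ene-1,2-dione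
Product: 21 4-hydroxy-3-isopropoxy-2-isopropylcyclobut-2-en-1-one
Conditions: LiAlH(OtBu)3, THF, −78 °C; pH 7 phosphate buffer
Reagents that add atoms: none
Why: Regioselective hydride 1,2-reduction of the more electrophilic carbonyl, the one next to the alkoxy-bearing carbon, because the other carbonyl is deactivated as a vinylogous ester (the new carbinol centre is racemic and is lost in step 13).

Step 12
Reactants: 21 4-hydroxy-3-isopropoxy-2-isopropylcyclobut-2-en-1-one
Product: 22 4-chloro-3-isopropoxy-2-isopropylcyclobut-2-en-1-one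
Conditions: SOCl2, pyridine, CH2Cl2, −20 → 0 °C; used crude
Reagents that add atoms: thionyl chloride (O=S(Cl)Cl)
Why: Deoxychlorination through the chlorosulfite under buffered conditions, chloride ending at C4 because the conjugated 4-chloro enone is the stable allylic isomer.

Step 13
Reactants: 17 (1R,4S,5R)-1-[(tert-butyldimethylsilyl)oxy]-9-(trimethylstannyl) tricyclic cycloheptatriene enol lactone, 22 4-chloro-3-isopropoxy-2-isopropylcyclobut-2-en-1-one
Product: 26 (1R,4S,5R)-1-[(tert-butyldimethylsilyl)oxy]-14-hydroxy-12-isopropoxyicetexa-6,8,10(20),11,13-pentaen-19,6-olide, via alkenylcyclobutenone 23 (not isolated), via dienylketene 24 (not isolated), via cyclohexadienone 25 (not isolated)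
Conditions: Pd2(dba)3 (2.5 mol%), tri(2-furyl)phosphine (10 mol%), 1,4-dioxane, 50 °C, then 90 °C
Reagents that add atoms: none
Why: Stille coupling at C4 of the chlorocyclobutenone followed by the cyclobutenone benzannulation cascade (4π electrocyclic ring opening to dienylketene 24, 6π electrocyclisation of the ketene carbon onto C8, tautomerisation), which builds ring C with C11 on C9 and the phenolic C14 on C8; the transient stereocentres of 23 and 25 disappear on aromatisation.

Step 14
Reactants: 26 (1R,4S,5R)-1-[(tert-butyldimethylsilyl)oxy]-14-hydroxy-12-isopropoxyicetexa-6,8,10(20),11,13-pentaen-19,6-olide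
Product: 27 (1R,4S,5R)-1-[(tert-butyldimethylsilyl)oxy]-12-isopropoxy-11,14-dioxoicetexa-6,8,10(20),12-tetraen-19,6-olide
Conditions: (KSO3)2NO, KH2PO4 buffer, acetone/H2O, 0 → 25 °C
Reagents that add atoms: potassium nitrosodisulfonate ([K+].[K+].[O]N(S(=O)(=O)[O-])S(=O)(=O)[O-])
Why: Teuber oxidation, in which the nitroxide radical converts a phenol with a free para position (C11–H) into the para-quinone under near-neutral conditions that spare the enol lactone.

Step 15
Reactants: 27 (1R,4S,5R)-1-[(tert-butyldimethylsilyl)oxy]-12-isopropoxy-11,14-dioxoicetexa-6,8,10(20),12-tetraen-19,6-olide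
Product: 28 (1R,4S,5R)-1-[(tert-butyldimethylsilyl)oxy]-12-hydroxy-11,14-dioxoicetexa-6,8,10(20),12-tetraen-19,6-olide
Conditions: BCl3, CH2Cl2, −78 °C; then pH 4 buffer
Reagents that add atoms: none
Why: Lewis-acid dealkylation of the vinylogous isopropyl ester, BCl3 chelating between the C11 carbonyl and the ether oxygen and releasing the secondary alkyl group as its chloride at a temperature where the secondary silyl ether and the enol lactone are inert.

Step 16
Reactants: 28 (1R,4S,5R)-1-[(tert-butyldimethylsilyl)oxy]-12-hydroxy-11,14-dioxoicetexa-6,8,10(20),12-tetraen-19,6-olide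
Product: 29 target
Conditions: HF·pyridine, pyridine, THF, 0 → 25 °C
Reagents that add atoms: none
Why: Buffered fluoride desilylation, which breaks only the Si–O bond and therefore retains the C1 configuration and leaves the enol lactone and hydroxyquinone untouched.

Compound list
1 | dimethyl 2-methylpentanedioate (dimethyl 2-methylglutarate, racemic) | COC(=O)C(C)CCC(=O)OC | starting material
2 | 5-methoxy-4-methyl-5-oxopentanoic acid (half ester with the free acid on the unbranched end, racemic) | COC(=O)C(C)CCC(=O)O | intermediate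
3 | methyl 5-chloro-2-methyl-5-oxopentanoate (acid chloride, formed in the flask) | COC(=O)C(C)CCC(=O)Cl | intermediate
4 | methyl 6-diazo-2-methyl-5-oxohexanoate | COC(=O)C(C)CCC(=O)C=[N+]=[N-] | intermediate
5 | 4-bromoanisole | COc1ccc(Br)cc1 | starting material
6 | methyl 5-(2-bromo-5-methoxybicyclo[4.1.0]hepta-2,4-dien-7-yl)-2-methyl-5-oxopentanoate (norcaradiene, formed in the flask) | COC(=O)C(C)CCC(=O)C1C2C(Br)=CC=C(OC)C12 | intermediate
7 | methyl 5-(3-bromo-6-methoxycyclohepta-2,4,6-trien-1-yl)-2-methyl-5-oxopentanoate (stereoisomer mixture) | COC(=O)C(C)CCC(=O)C1C=C(OC)C=CC(Br)=C1 | intermediate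
8 | methyl 5-(6-bromo-3-methoxycyclohepta-1,3,6-trien-1-yl)-2-methyl-5-oxopentanoate (conjugated isomer drawn with the ring CH2 at C8; its double-bond isomers react alike; formed in the flask) | COC(=O)C(C)CCC(=O)C1=CC(OC)=CCC(Br)=C1 | intermediate
9 | 5-bromo-1-methoxy-3-(5-methoxy-4-methyl-5-oxopentanoyl)cycloheptatrienylium tetrafluoroborate (formed in the flask) | C[O+]=C1C=CC(Br)=CC(C(=O)CCC(C)C(=O)OC)=C1.F[B-](F)(F)F | intermediate
10 | methyl 5-(6-bromo-3-oxocyclohepta-1,4,6-trien-1-yl)-2-methyl-5-oxopentanoate (tropone keto ester) | COC(=O)C(C)CCC(=O)C1=CC(=O)C=CC(Br)=C1 | intermediate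
11 | methyl (5R)-5-(6-bromo-3-oxocyclohepta-1,4,6-trien-1-yl)-5-hydroxy-2-methylpentanoate (both C2 epimers of the chain) | COC(=O)C(C)CC[C@@H](O)C1=CC(=O)C=CC(Br)=C1 | intermediate
12 | methyl (5R)-5-(6-bromo-3-oxocyclohepta-1,4,6-trien-1-yl)-5-[(tert-butyldimethylsilyl)oxy]-2-methylpentanoate | COC(=O)C(C)CC[C@@H](O[Si](C)(C)C(C)(C)C)C1=CC(=O)C=CC(Br)=C1 | intermediate
13 | (5R)-5-(6-bromo-3-oxocyclohepta-1,4,6-trien-1-yl)-5-[(tert-butyldimethylsilyl)oxy]-2-methylpentanoic acid | OC(=O)C(C)CC[C@@H](O[Si](C)(C)C(C)(C)C)C1=CC(=O)C=CC(Br)=C1 | intermediate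
14 | (5R)-5-(6-bromo-3-oxocyclohepta-1,4,6-trien-1-yl)-5-[(tert-butyldimethylsilyl)oxy]-2-methylpentanoyl chloride (formed in the flask) | ClC(=O)C(C)CC[C@@H](O[Si](C)(C)C(C)(C)C)C1=CC(=O)C=CC(Br)=C1 | intermediate
15 | (5R)-5-(6-bromo-3-oxocyclohepta-1,4,6-trien-1-yl)-5-[(tert-butyldimethylsilyl)oxy]-2-methylpent-1-en-1-one (tropone-tethered methylketene, formed in the flask) | O=C=C(C)CC[C@@H](O[Si](C)(C)C(C)(C)C)C1=CC(=O)C=CC(Br)=C1 | intermediate
16 | (1R,4S,5R)-9-bromo-1-[(tert-butyldimethylsilyl)oxy]-4-methyl tricyclic enol lactone: cyclohexane ring A (C1–C5, C10) fused at C5–C10 to cycloheptatriene ring B (C6=C7, C8=C9, C10=C20), γ-lactone C4–C19(=O)–O–C6, C19 and the C1 oxygen on one face, C18 methyl and H5 on the other | BrC1=CC=C2OC(=O)[C@@]3(C)CC[C@@H](O[Si](C)(C)C(C)(C)C)C(=C1)[C@@H]23 | intermediate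
17 | 9-trimethylstannyl analogue of 16, (1R,4S,5R) | C[Sn](C)(C)C1=CC=C2OC(=O)[C@@]3(C)CC[C@@H](O[Si](C)(C)C(C)(C)C)C(=C1)[C@@H]23 | intermediate
18 | diisopropyl squarate (3,4-diisopropoxycyclobut-3-ene-1,2-dione) | CC(C)OC1=C(OC(C)C)C(=O)C1=O | starting material
19 | 4-hydroxy-2,3-diisopropoxy-4-isopropylcyclobut-2-en-1-one (formed in the flask) | CC(C)OC1=C(OC(C)C)C(O)(C(C)C)C1=O | intermediate
20 | 3-isopropoxy-4-isopropylcyclobut-3-ene-1,2-dione | CC(C)OC1=C(C(C)C)C(=O)C1=O | intermediate
21 | 4-hydroxy-3-isopropoxy-2-isopropylcyclobut-2-en-1-one (racemic) | CC(C)OC1=C(C(C)C)C(=O)C1O | intermediate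
22 | 4-chloro-3-isopropoxy-2-isopropylcyclobut-2-en-1-one (racemic) | CC(C)OC1=C(C(C)C)C(=O)C1Cl | intermediate
23 | 3-isopropoxy-2-isopropyl-4-(C9-yl of the tricyclic enol lactone)cyclobut-2-en-1-one (epimers at the cyclobutenone carbon, formed in the flask) | CC(C)OC1=C(C(C)C)C(=O)C1C4=CC=C2OC(=O)[C@@]3(C)CC[C@@H](O[Si](C)(C)C(C)(C)C)C(=C4)[C@@H]23 | intermediate
24 | dienylketene O=C=C13(iPr)–C12(OiPr)=C11H–C9 with C13 and C9 cis on C12=C11 (formed in the flask) | O=C=C(C(C)C)/C(OC(C)C)=C\C4=CC=C2OC(=O)[C@@]3(C)CC[C@@H](O[Si](C)(C)C(C)(C)C)C(=C4)[C@@H]23 | intermediate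
25 | cyclohexa-2,4-dienone with C14=O, sp3 C8–H and C9=C11 (keto tautomer of 26, formed in the flask) | O=C1C(C(C)C)=C(OC(C)C)C=C4C1C=C2OC(=O)[C@@]3(C)CC[C@@H](O[Si](C)(C)C(C)(C)C)C(=C4)[C@@H]23 | intermediate
26 | (1R,4S,5R)-1-[(tert-butyldimethylsilyl)oxy]-14-hydroxy-12-isopropoxyicetexa-6,8,10(20),11,13-pentaen-19,6-olide (ring C aromatic, C11–H free) | Oc1c(C(C)C)c(OC(C)C)cc4c1C=C2OC(=O)[C@@]3(C)CC[C@@H](O[Si](C)(C)C(C)(C)C)C(=C4)[C@@H]23 | intermediate
27 | (1R,4S,5R)-1-[(tert-butyldimethylsilyl)oxy]-12-isopropoxy-11,14-dioxoicetexa-6,8,10(20),12-tetraen-19,6-olide | CC(C)C1=C(OC(C)C)C(=O)C2=C(C=C3OC(=O)[C@@]4(C)CC[C@@H](O[Si](C)(C)C(C)(C)C)C(=C2)[C@@H]34)C1=O | intermediate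
28 | (1R,4S,5R)-1-[(tert-butyldimethylsilyl)oxy]-12-hydroxy-11,14-dioxoicetexa-6,8,10(20),12-tetraen-19,6-olide | CC(C)C1=C(O)C(=O)C2=C(C=C3OC(=O)[C@@]4(C)CC[C@@H](O[Si](C)(C)C(C)(C)C)C(=C2)[C@@H]34)C1=O | intermediate
29 | (1R,4S,5R)-1,12-dihydroxy-11,14-dioxoicetexa-6,8,10(20),12-tetraen-19,6-olide | CC(C)C1=C(O)C(=O)C2=C(C=C3OC(=O)[C@@]4(C)CC[C@@H](O)C(=C2)[C@@H]34)C1=O | target

Total step count: 16 (steps 1–9 and 13–16 in the main line, steps 10–12 for the cyclobutenone).
Longest linear sequence: 13 steps (1–9, 13–16).

Steps most likely to fail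

Step 8 (the proposed [8+2] closure). The ketene may be consumed by dimerisation or by cyclobutanone formation at the C5=C10 bond before the tropone oxygen engages, or ring A may close with the silyloxy group axial, which would invert C4/C5 relative to C1. The fallback uses known reaction types, sets out from ester 12 and returns at 16. LiN(iPr)2 in THF at −78 °C generates the ester enolate, which adds intramolecularly to C5 of the tropone (eight-fold conjugate addition of a carbon nucleophile to a tropone, lithium bridging the enolate and tropone oxygens so that C19 should end up cis to C6); an acetic acid quench gives the cyclohepta-3,5-dienone keto ester F1. LiI in ethyl acetate at 75 °C removes the ester methyl group by SN2 attack to give the keto acid F2. Activation of F2 with 1-chloro-N,N,2-trimethylprop-1-en-1-amine and Et3N at 0 °C enolises the ketone toward the doubly activated C7 methylene and closes the enol lactone, which is 16.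

Step 13 (Stille coupling and benzannulation). The dienylstannane may be lost by protodestannylation, the cyclobutenyl–palladium intermediate may couple at its other allylic terminus, or hydrogen may migrate around ring B at the temperature needed for ring opening. The fallback replaces the cross-coupling by carbonyl addition and a Moore rearrangement; it sets out from bromide 16 and dione 20 and returns at quinone 27, so that steps 9, 11, 12 and 14 are not needed. Bromine–lithium exchange with t-BuLi (2 equiv) in THF/Et2O at −100 °C gives the alkenyllithium F3, which is quenched at once with 20 and adds to the carbonyl next to the alkoxy-bearing carbon to give the 4-alkenyl-4-hydroxycyclobutenone F4. Heating F4 in toluene at 80 °C (ring opening, 6π closure onto C8, tautomerisation) gives the hydroquinone F5, and Ag2O in CH2Cl2 oxidises F5 to 27. The exposure of the enol lactone to an organolithium is the reason this is held in reserve.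

Step 5 (asymmetric transfer hydrogenation). Hydride may be delivered to the ring (conjugate reduction of the acyl tropone), or enantioselection may be poor because the troponyl group does not behave as an aryl group. The fallback replaces asymmetric catalysis by resolution; it sets out from ketone 10 and returns at 11. Luche reduction (NaBH4, CeCl3·7H2O, MeOH, −78 °C) gives the racemic carbinol F6. Burkholderia cepacia lipase with vinyl acetate in MTBE should acetylate the (R)-enantiomer, as it does for 1-arylalkanols, to give the (R)-acetate F7 and leave the (S)-carbinol F8, which is returned to 10 with MnO2 in CH2Cl2. Methanolysis of F7 (K2CO3, MeOH, 0 °C) gives 11.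

Further compounds
F1 | step 8 | methyl (1R,4S,5R)-9-bromo-1-[(tert-butyldimethylsilyl)oxy]-4-methyl-6-oxo bicyclic keto ester (ring A fused at C5–C10 to a cyclohepta-dienone ring B with C7H2, C8=C9, C10=C20; CO2Me on C4 cis to C6) | COC(=O)[C@@]1(C)CC[C@@H](O[Si](C)(C)C(C)(C)C)C2=CC(Br)=CCC(=O)[C@@H]12
F2 | step 8 | carboxylic acid corresponding to F1 | OC(=O)[C@@]1(C)CC[C@@H](O[Si](C)(C)C(C)(C)C)C2=CC(Br)=CCC(=O)[C@@H]12
F3 | step 13 | 9-lithio analogue of 16 | [Li]C1=CC=C2OC(=O)[C@@]3(C)CC[C@@H](O[Si](C)(C)C(C)(C)C)C(=C1)[C@@H]23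
F4 | step 13 | 4-hydroxy-3-isopropoxy-2-isopropyl-4-(C9-yl of the tricyclic enol lactone)cyclobut-2-en-1-one | CC(C)OC1=C(C(C)C)C(=O)C1(O)C4=CC=C2OC(=O)[C@@]3(C)CC[C@@H](O[Si](C)(C)C(C)(C)C)C(=C4)[C@@H]23
F5 | step 13 | 11,14-hydroquinone of 27 | Oc1c(C(C)C)c(OC(C)C)c(O)c4c1C=C2OC(=O)[C@@]3(C)CC[C@@H](O[Si](C)(C)C(C)(C)C)C(=C4)[C@@H]23
F6 | step 5 | methyl 5-(6-bromo-3-oxocyclohepta-1,4,6-trien-1-yl)-5-hydroxy-2-methylpentanoate (racemic at the carbinol) | COC(=O)C(C)CCC(O)C1=CC(=O)C=CC(Br)=C1
F7 | step 5 | methyl (5R)-5-acetoxy-5-(6-bromo-3-oxocyclohepta-1,4,6-trien-1-yl)-2-methylpentanoate | COC(=O)C(C)CC[C@@H](OC(C)=O)C1=CC(=O)C=CC(Br)=C1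
F8 | step 5 | methyl (5S)-5-(6-bromo-3-oxocyclohepta-1,4,6-trien-1-yl)-5-hydroxy-2-methylpentanoate | COC(=O)C(C)CC[C@H](O)C1=CC(=O)C=CC(Br)=C1
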